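**Plan**

- Numbering: C1 is the quaternary carbinol carrying the exocyclic C7, C2 the ketone, C3=C4 the alkene, C5 the free carbinol, C6 the benzoate carbon. β is the face of the C1 hydroxyl, α the face of C7.
- Retrosynthesis: the two benzoate acyl–O bonds and the C3=C4 double bond are cut first, giving a saturated ketone. The C6–O bond is then traced to a C7-bound carbonate oxygen that opens a C5–C6 epoxide. Last come the epoxide C–O bonds (C5=C6 alkene), the C1–O bond (α-hydroxylation of a β-keto ester) and the dihydroarene (Birch reduction).
- Forward: the carbocycle is the benzene ring of methyl 2-methoxybenzoate and C7 is its ester carbon, so no C–C bond is made. The epoxide ring forms in step 6 and is exchanged in step 7 for a six-membered cyclic carbonate, which is opened again in step 9.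
- Enabling feature: C7 and O6 are cis on the adjacent ring carbons C1 and C6, while O5 is trans to O6 and cis to the C1 hydroxyl. A carbonate oxygen hanging from C7 can therefore reach a β C5–C6 epoxide only at C6 and only from the α face, closing a cis-fused 1,3-dioxan-2-one and leaving O5 where the epoxide placed it.
- Stereochemistry: C1 comes from a catalytic enantioselective α-hydroxylation, C5 from epoxidation directed by the C1 hydroxyl, C6 from the invertive intramolecular epoxide opening.

Key step: step 7

Assumption: the sense of induction in step 2 follows the antipode of the ligand; the antipode that gives the (R)-hydroxy keto ester is used and the assignment is confirmed by correlation before scale-up.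
Remark: the triol of step 3 and its tert-butyl carbonate are carried as mixtures of epimers at the C2 carbinol, which converge when C2 is oxidised in step 5.

**Route**

Step 1
Reactants: 1 methyl 2-methoxybenzoate
Product: 3 methyl 6-oxocyclohex-2-ene-1-carboxylate, via methyl 2-methoxycyclohexa-2,5-diene-1-carboxylate 2 (not isolated)
Conditions: K, liq. NH3/THF, t-BuOH (1 equiv), −78 °C; NH4Cl; then crude in THF, 1 M HCl, 0 °C → rt, under argon
Reagents that add atoms: water, O
Why: Birch reduction of the benzoate should place the two new hydrogens on the ester-bearing carbon and the carbon para to it, leaving the methoxy group on a double bond, and dilute acid then hydrolyses only this enol ether to the ketone while the C5=C6 double bond stays where the later epoxide is needed.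

Step 2
Reactants: 3 methyl 6-oxocyclohex-2-ene-1-carboxylate
Product: 4 methyl (1R)-1-hydroxy-6-oxocyclohex-2-ene-1-carboxylate
Conditions: Ni(ClO4)2·6H2O (10 mol %), DBFOX-Ph (11 mol %), 4 Å MS, CH2Cl2, 0 °C; (±)-2-(phenylsulfonyl)-3-phenyloxaziridine (1.2 equiv)
Reagents that add atoms: 2-(phenylsulfonyl)-3-phenyloxaziridine, O=S(=O)(c1ccccc1)N1OC1c1ccccc1
Why: Catalytic enantioselective α-hydroxylation of a β-keto ester, in which the substrate binds the chiral nickel(II) complex as its bidentate enolate and the oxaziridine should transfer oxygen to the doubly activated C1 on the unshielded face, setting the quaternary carbinol.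

Step 3
Reactants: 4 methyl (1R)-1-hydroxy-6-oxocyclohex-2-ene-1-carboxylate
Product: 5 (2S)-2-(hydroxymethyl)cyclohex-3-ene-1,2-diol (the C1/C2/C7 triol of the route numbering; C2 carbinol as both epimers)
Conditions: LiAlH4 (2.5 equiv), THF, −40 → 0 °C; aq. NaOH work-up
Reagents that add atoms: none
Why: Hydride reduction with LiAlH4 takes the ester to the primary C7 alcohol and the ketone to a C2 carbinol that step 5 re-oxidises, which avoids acid-catalysed ketalisation of an α-hydroxy β-keto ester prone to acyl shift, and C1 cannot epimerise because it bears no hydrogen.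

Step 4
Reactants: 5 (2S)-2-(hydroxymethyl)cyclohex-3-ene-1,2-diol; 6 di-tert-butyl dicarbonate
Product: 7 tert-butyl [(1S)-1,6-dihydroxycyclohex-2-en-1-yl]methyl carbonate (C7 tert-butyl carbonate of 5; C2 carbinol of the route numbering as both epimers)
Conditions: Boc2O (1.05 equiv), N-methylimidazole (0.2 equiv), CH2Cl2, 0 °C
Reagents that add atoms: di-tert-butyl dicarbonate, CC(C)(C)OC(=O)OC(=O)OC(C)(C)C
Why: Nucleophile-catalysed O-acylation with one equivalent of Boc anhydride at 0 °C should take only the primary C7 hydroxyl, the secondary and tertiary hydroxyls being far slower.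

Step 5
Reactants: 7 tert-butyl [(1S)-1,6-dihydroxycyclohex-2-en-1-yl]methyl carbonate
Product: 8 tert-butyl [(1S)-1-hydroxy-6-oxocyclohex-2-en-1-yl]methyl carbonate
Conditions: Dess–Martin periodinane (1.3 equiv), pyridine (3 equiv), CH2Cl2, 0 °C → rt
Reagents that add atoms: none
Why: Dess–Martin oxidation converts the only oxidisable (secondary) hydroxyl into the C2 ketone under buffered, near-neutral conditions that leave the tert-butyl carbonate, the tertiary alcohol and the alkene untouched.

Step 6
Reactants: 8 tert-butyl [(1S)-1-hydroxy-6-oxocyclohex-2-en-1-yl]methyl carbonate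
Product: 9 C7 tert-butyl carbonate of the C5–C6 β-epoxy ketol (epoxide syn to the C1 hydroxyl, C2 ketone, C3–C4 saturated)
Conditions: VO(acac)2 (5 mol %), t-BuOOH (1.5 equiv, decane solution), CH2Cl2, 0 °C → rt
Reagents that add atoms: tert-butyl hydroperoxide, CC(C)(C)OO
Why: Hydroxyl-directed epoxidation, in which the vanadium(V) alkoxide of the tertiary allylic C1 alcohol should deliver the peroxide oxygen to C5=C6 on the face of that hydroxyl, setting C5 and C6 as the β-epoxide, while the metal peroxide does not attack the ketone as a peracid could by Baeyer–Villiger oxidation.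

Step 7
Reactants: 9 C7 tert-butyl carbonate of the C5–C6 β-epoxy ketol
Product: 10 cyclic carbonate (cis-fused 1,3-dioxan-2-one spanning O7 and the α-oxygen on C6; C1 and C5 hydroxyls free and β; C2 ketone)
Conditions: BF3·OEt2 (1.5 equiv), CH2Cl2, −78 → −20 °C; aq. NaHCO3
Reagents that add atoms: none
Why: Boron trifluoride coordinates the epoxide oxygen and the carbonyl oxygen of the C7 tert-butyl carbonate attacks C6 from the α face, anti to the breaking C6–O bond; the tert-butoxy dioxanylium ion so formed loses isobutene to leave the 1,3-dioxan-2-one, and the epoxide oxygen stays on C5 as the β-hydroxyl. The closest known reaction type is the Lewis-acid-promoted cyclisation of epoxy tert-butyl carbonates to cyclic carbonates. The one ring that closes is the six-membered carbonate, by a 6-exo-tet attack at C6 that gives a cis-fused bicycle, whereas attack at C5 would be a 7-endo closure. The new C6–O stereocentre is controlled by the substrate: the tether hangs from C7 on the α face and the epoxide lies on the β face, so only invertive opening is possible, and the half-chair with C7 pseudo-equatorial lets it proceed as a trans-diaxial opening. The step needs regioselectivity for C6, which the tether length secures, and chemoselectivity over other cationic pathways: the C1 hydroxyl is syn to the epoxide and cannot reach the backside of either carbon, a semipinacol shift from C1 would put positive charge next to the C2 carbonyl, and the saturated C3–C4 bond keeps C5 from ionising as an allylic centre.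

Step 8
Reactants: 10 cyclic carbonate
Product: 11 C5 O-tert-butyldimethylsilyl ether of 10
Conditions: TBSCl (1.5 equiv), imidazole (3 equiv), DMF, rt
Reagents that add atoms: tert-butyldimethylsilyl chloride, CC(C)(C)[Si](C)(C)Cl
Why: Silyl ether formation at the secondary C5 hydroxyl, which the hindered tertiary C1 hydroxyl does not follow under these conditions, masks the one oxygen that must not be benzoylated.

Step 9
Reactants: 11 C5 O-TBS cyclic carbonate
Product: 12 5β-(tert-butyldimethylsilyloxy)-1β,6α-dihydroxy-1-(hydroxymethyl)cyclohexan-2-one (route numbering)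
Conditions: K2CO3 (0.1 equiv), MeOH, −10 → 0 °C; AcOH quench
Reagents that add atoms: none
Why: Base-catalysed transesterification (methanolysis) of the reactive six-membered cyclic carbonate gives the diol and dimethyl carbonate, and catalytic base at low temperature with an early quench should keep retro-aldol cleavage of the β-hydroxy ketone and silyl migration from O5 to O6 from competing.

Step 10
Reactants: 12 C5 O-TBS triol; 13 benzoyl chloride
Product: 14 C6,C7-dibenzoate of 12 (C1 hydroxyl free)
Conditions: BzCl (2.4 equiv), pyridine, DMAP (0.1 equiv), CH2Cl2, 0 °C → rt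
Reagents that add atoms: benzoyl chloride, O=C(Cl)c1ccccc1
Why: DMAP-catalysed acylation benzoylates the primary C7 and secondary C6 hydroxyls, while the tertiary C1 hydroxyl next to the ketone is too hindered and too weakly nucleophilic to react.

Step 11
Reactants: 14 C6,C7-dibenzoate
Product: 15 C5 O-tert-butyldimethylsilyl ether of the target (C3=C4 enone)
Conditions: IBX (2.5 equiv), 4-methoxypyridine N-oxide (2.5 equiv), DMSO, rt → 40 °C
Reagents that add atoms: none
Why: IBX dehydrogenation of a ketone to its enone can only occur between C3 and C4 because C1 is quaternary, and its non-basic conditions should tolerate the free tertiary alcohol, the benzoates and the silyl ether.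

Step 12
Reactants: 15 C5 O-TBS enone
Product: 16 [(1R,2S,3R)-2-(benzoyloxy)-1,3-dihydroxy-6-oxocyclohex-4-en-1-yl]methyl benzoate (target)
Conditions: HF·pyridine, pyridine, THF, 0 °C → rt
Reagents that add atoms: none
Why: Desilylation with buffered HF·pyridine frees the C5 hydroxyl under mildly acidic conditions, avoiding the base-induced benzoyl shift from O6 to O5 and the elimination that a γ-oxygenated enone could undergo.

**Compound list**

1 | methyl 2-methoxybenzoate | COC(=O)c1ccccc1OC | starting material
2 | methyl 2-methoxycyclohexa-2,5-diene-1-carboxylate | COC(=O)C1C=CCC=C1OC | intermediate (not isolated)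
3 | methyl 6-oxocyclohex-2-ene-1-carboxylate (racemic, in equilibrium with its enol) | COC(=O)C1C=CCCC1=O | intermediate
4 | methyl (1R)-1-hydroxy-6-oxocyclohex-2-ene-1-carboxylate | COC(=O)[C@]1(O)C(=O)CCC=C1 | intermediate
5 | (2S)-2-(hydroxymethyl)cyclohex-3-ene-1,2-diol (both epimers at the secondary carbinol) | OC[C@]1(O)C(O)CCC=C1 | intermediate
6 | di-tert-butyl dicarbonate | CC(C)(C)OC(=O)OC(=O)OC(C)(C)C | starting material
7 | tert-butyl [(1S)-1,6-dihydroxycyclohex-2-en-1-yl]methyl carbonate (both epimers at the secondary carbinol) | CC(C)(C)OC(=O)OC[C@]1(O)C(O)CCC=C1 | intermediate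
8 | tert-butyl [(1S)-1-hydroxy-6-oxocyclohex-2-en-1-yl]methyl carbonate | CC(C)(C)OC(=O)OC[C@]1(O)C(=O)CCC=C1 | intermediate
9 | C7 tert-butyl carbonate of the C5–C6 β-epoxy ketol (epoxide syn to the C1 hydroxyl) | CC(C)(C)OC(=O)OC[C@]1(O)C(=O)CC[C@H]2O[C@@H]12 | intermediate
10 | cis-fused cyclic carbonate spanning O7 and O6, C1 and C5 hydroxyls free | O=C1OC[C@]2(O)C(=O)CC[C@@H](O)[C@@H]2O1 | intermediate
11 | C5 O-TBS ether of 10 | O=C1OC[C@]2(O)C(=O)CC[C@@H](O[Si](C)(C)C(C)(C)C)[C@@H]2O1 | intermediate
12 | 5β-(tert-butyldimethylsilyloxy)-1β,6α-dihydroxy-1-(hydroxymethyl)cyclohexan-2-one (route numbering) | OC[C@]1(O)C(=O)CC[C@@H](O[Si](C)(C)C(C)(C)C)[C@@H]1O | intermediate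
13 | benzoyl chloride | O=C(Cl)c1ccccc1 | starting material
14 | C6,C7-dibenzoate of 12 | O=C(OC[C@]1(O)C(=O)CC[C@@H](O[Si](C)(C)C(C)(C)C)[C@@H]1OC(=O)c1ccccc1)c1ccccc1 | intermediate
15 | C5 O-TBS ether of the target | O=C(OC[C@]1(O)C(=O)C=C[C@@H](O[Si](C)(C)C(C)(C)C)[C@@H]1OC(=O)c1ccccc1)c1ccccc1 | intermediate
16 | [(1R,2S,3R)-2-(benzoyloxy)-1,3-dihydroxy-6-oxocyclohex-4-en-1-yl]methyl benzoate | O=C(OC[C@]1(O)C(=O)C=C[C@@H](O)[C@@H]1OC(=O)c1ccccc1)c1ccccc1 | target

**Count and risks**

Total steps: 12. Longest linear sequence: 12 steps, from methyl 2-methoxybenzoate.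

The three steps most likely to fail are steps 2, 7 and 6.

Step 2. The hydroxylation may proceed with low enantioselectivity on a small methyl ester, and oxygen transfer may be diverted to C5 of the dienol or accompanied by aromatisation. The fallback replaces catalyst control by an auxiliary-based resolution. β-Keto ester 3 is transesterified with (−)-menthol (DMAP cat., toluene, reflux, methanol distilled off) to the menthyl keto ester F1. Hydroxylation with the same oxaziridine under achiral catalysis (Ni(ClO4)2·6H2O without ligand) should give the menthyl (1R)-hydroxy keto ester F2 together with its C1 epimer F3, to be separated by crystallisation or chromatography. LiAlH4 reduction of F2 releases menthol and gives triol 5, where the route is rejoined.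

Step 7. The carbonate carbonyl may be too weak a nucleophile for an epoxide carbon deactivated by the neighbouring carbinol and ketone, so that fluoride transfer from the Lewis acid, a hydride shift of the epoxide or an acyloin-type shift of the α-ketol could take over. The fallback keeps the same bond and the same ring but uses a more nucleophilic urethane tether. Triol 5 is treated with phenyl isocyanate (1 equiv, pyridine, 0 °C) to give the C7 N-phenylcarbamate F4. This is oxidised with Dess–Martin periodinane to the ketone F5 and epoxidised (VO(acac)2, t-BuOOH) to the β-epoxide F6. BF3·OEt2 or Et2AlCl at low temperature should then close the cyclic N-phenyliminocarbonate F7 through the urethane oxygen, and dilute aqueous acid hydrolyses it to carbonate 10 with loss of aniline.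

Step 6. Oxygen delivery to an electron-poor double bond from a hydroxyl that is part of an α-ketol may be slow, and oxidative degradation of the α-ketol by the vanadium peroxide or erosion of facial selectivity on forcing may follow. The fallback epoxidises at the carbinol oxidation level and oxidises afterwards. Carbonate 7 is treated with mCPBA (NaHCO3, CH2Cl2, 0 °C), where the C1 hydroxyl directs the peracid to the β face and no ketone is present, to give the epoxy diol F8. Dess–Martin oxidation of its C2 carbinol then gives epoxy ketol 9.

Further compounds
F1 | step 2 | (1R,2S,5R)-menthyl 6-oxocyclohex-2-ene-1-carboxylate | CC(C)[C@@H]1CC[C@@H](C)C[C@H]1OC(=O)C1C=CCCC1=O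
F2 | step 2 | (1R,2S,5R)-menthyl (1R)-1-hydroxy-6-oxocyclohex-2-ene-1-carboxylate | CC(C)[C@@H]1CC[C@@H](C)C[C@H]1OC(=O)[C@]1(O)C(=O)CCC=C1
F3 | step 2 | (1R,2S,5R)-menthyl (1S)-1-hydroxy-6-oxocyclohex-2-ene-1-carboxylate | CC(C)[C@@H]1CC[C@@H](C)C[C@H]1OC(=O)[C@@]1(O)C(=O)CCC=C1
F4 | step 7 | C7 N-phenylcarbamate of triol 5 (both epimers at the secondary carbinol) | O=C(Nc1ccccc1)OC[C@]1(O)C(O)CCC=C1
F5 | step 7 | [(1S)-1-hydroxy-6-oxocyclohex-2-en-1-yl]methyl N-phenylcarbamate | O=C(Nc1ccccc1)OC[C@]1(O)C(=O)CCC=C1
F6 | step 7 | C7 N-phenylcarbamate of the C5–C6 β-epoxy ketol | O=C(Nc1ccccc1)OC[C@]1(O)C(=O)CC[C@H]2O[C@@H]12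
F7 | step 7 | cyclic N-phenyliminocarbonate spanning O7 and O6, C1 and C5 hydroxyls free | c1ccccc1N=C1OC[C@]2(O)C(=O)CC[C@@H](O)[C@@H]2O1
F8 | step 6 | C7 tert-butyl carbonate of the C5–C6 β-epoxy C1,C2-diol (both epimers at C2) | CC(C)(C)OC(=O)OC[C@]1(O)C(O)CC[C@H]2O[C@@H]12
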